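**Plan**

- Retrosynthesis: cut the four benzyl O–C bonds; then, together, the ring A C4–O and C5–CHO bonds (aryne plus DMF); then C5–Si and the triflate O–S bond; then the diaryl ether C6–O bond (SNAr); last the ring B–CH2 bond (aryllithium plus aldehyde) and the ring B C1'–O bond (Baeyer–Villiger).
- Forward: no ring is built, all three benzene rings are bought. Orcylaldehyde supplies rings B and C, joined in steps 1–5. Ring A (4-bromo-2-fluoro-6-methylbenzaldehyde) is attached through the ether oxygen in step 6 and converted into the ortho-silyl triflate in steps 7–13.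
- Enabling feature: in ring A the C4 hydroxyl, the C5 formyl carbon and the C6 aryloxy oxygen sit on three neighbouring carbons. A 3-aryloxy-aryne and a formamide C=O deliver exactly this O, C, O triad when oxygen adds to the aryne carbon remote from the aryloxy group.
- The C1 ester is carried as an aldehyde, then a dimethyl acetal, through the organolithium step, because a methyl ortho-toluate would be attacked or deprotonated at the methyl group.
- Stereochemistry: the target is achiral. The only sp3 centres formed (carbinol in step 4, aminal carbon in step 14) are racemic and are destroyed.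

Key step: step 14

Remark: ring A is numbered C1 (carries the ester carbon), C2 (methyl), C3 (H), C4 (oxygen), C5, C6 (aryloxy); systematic names in the list count the other way round. In names, ArO– means the ring B–C unit 2,4-bis(benzyloxy)-3-[2,4-bis(benzyloxy)-6-methylbenzyl]-6-methylphenoxy. 4-Bromo-2-fluoro-6-methylbenzaldehyde is assumed to be a catalogue compound.

**Route**

Step 1
Reactants: 1 2,4-dihydroxy-6-methylbenzaldehyde (orcylaldehyde)
Product: 2 2,4-bis(benzyloxy)-6-methylbenzaldehyde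
Conditions: BnBr, K2CO3, DMF, 60 °C
Reagents that add atoms: benzyl bromide, BrCc1ccccc1
Why: Williamson ether synthesis; both phenoxides, including the chelated ortho one on warming, should be alkylated by benzyl bromide.

Step 2
Reactants: 2 2,4-bis(benzyloxy)-6-methylbenzaldehyde
Product: 4 2,4-bis(benzyloxy)-6-methylphenol, via aryl formate 3 (not isolated)
Conditions: mCPBA, CH2Cl2, 0 °C → rt; then K2CO3 (cat.), MeOH
Reagents that add atoms: 3-chloroperoxybenzoic acid, OOC(=O)c1cccc(Cl)c1
Why: Baeyer–Villiger (Dakin-type) oxidation, in which the electron-rich dialkoxyaryl group migrates in preference to hydride and the formate is then cleaved by methanolysis.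

Step 3
Reactants: 4 2,4-bis(benzyloxy)-6-methylphenol
Product: 5 1,5-bis(benzyloxy)-2-(methoxymethoxy)-3-methylbenzene
Conditions: NaH, DMF, 0 °C; MOMCl, 0 °C → rt
Reagents that add atoms: chloromethyl methyl ether, COCCl
Why: O-alkylation of the sodium phenoxide (Williamson type) masks the acidic OH for the organolithium step with a group that acid later removes without touching benzyl ethers.

Step 4
Reactants: 5 1,5-bis(benzyloxy)-2-(methoxymethoxy)-3-methylbenzene; 2 2,4-bis(benzyloxy)-6-methylbenzaldehyde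
Product: 7 racemic [2,4-bis(benzyloxy)-6-methylphenyl][2,6-bis(benzyloxy)-3-(methoxymethoxy)-4-methylphenyl]methanol, via aryllithium 6 (not isolated)
Conditions: n-BuLi, TMEDA, THF, 0 °C; then 2, −78 °C → rt; H2O
Reagents that add atoms: none
Why: Directed ortho-metalation at the C–H flanked by both benzyloxy oxygens (as in 1,3-bis(benzyloxy)benzene) followed by 1,2-addition of the aryllithium to the aldehyde; the new carbinol centre is racemic and is removed in step 5.

Step 5
Reactants: 7 racemic diaryl carbinol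
Product: 9 2,4-bis(benzyloxy)-3-[2,4-bis(benzyloxy)-6-methylbenzyl]-6-methylphenol, via diarylmethane MOM ether 8 (not isolated)
Conditions: Et3SiH, TFA, CH2Cl2, −20 °C; then HCl (2 M in MeOH), 40 °C
Reagents that add atoms: none
Why: Ionic hydrogenation, in which the doubly benzylic, oxygen-stabilised cation is reduced by the silane, followed by acid methanolysis of the MOM acetal under conditions that should leave aryl benzyl ethers intact.

Step 6
Reactants: 9 ring B–C phenol; 10 4-bromo-2-fluoro-6-methylbenzaldehyde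
Product: 11 4-bromo-2-(ArO)-6-methylbenzaldehyde
Conditions: Cs2CO3, DMF, 90 °C, Ar
Reagents that add atoms: none
Why: Nucleophilic aromatic substitution (addition–elimination) of the fluoride ortho to the formyl group by the cesium phenoxide; fluoride is displaced far faster than the para bromide, and attack perpendicular to the ring tolerates the two ortho substituents of the nucleophile.

Step 7
Reactants: 11 4-bromo-2-(ArO)-6-methylbenzaldehyde
Product: 12 4-bromo-2-(ArO)-6-methylbenzaldehyde dimethyl acetal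
Conditions: HC(OMe)3, p-TsOH (cat.), MeOH/CH2Cl2, rt; Et3N quench
Reagents that add atoms: trimethyl orthoformate, COC(OC)OC
Why: Acid-catalysed acetalisation with orthoformate as dehydrating agent removes the electrophilic carbonyl, and with it the acidity of the neighbouring methyl group, before hydroxide and butyllithium are used.

Step 8
Reactants: 12 bromo acetal
Product: 13 4-(dimethoxymethyl)-3-(ArO)-5-methylphenol
Conditions: Pd2(dba)3 (cat.), t-BuXPhos (cat.), KOH, 1,4-dioxane/H2O, 100 °C; pH 7 buffer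
Reagents that add atoms: potassium hydroxide, [K+].[OH-]
Why: Palladium-catalysed hydroxylation of an unhindered aryl bromide (Buchwald-type C–O coupling with hydroxide), to which the acetal, the benzyl ethers and the diaryl ether are inert.

Step 9
Reactants: 13 phenol acetal
Product: 14 4-(dimethoxymethyl)-3-(ArO)-5-methylphenyl N-isopropylcarbamate
Conditions: i-PrNCO, Et3N (cat.), CH2Cl2, rt
Reagents that add atoms: isopropyl isocyanate, CC(C)N=C=O
Why: Base-catalysed addition of the phenol to the isocyanate installs a carbamate that directs the metalation in step 10 and is later removable by E1cB elimination.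

Step 10
Reactants: 14 N-isopropylcarbamate acetal
Product: 18 4-formyl-3-(ArO)-5-methyl-2-(trimethylsilyl)phenyl N-isopropylcarbamate, via N-TBS carbamate 15 (not isolated), via C5-lithio N-TBS carbamate 16 (not isolated), via C5-silyl N-TBS carbamate acetal 17 (not isolated)
Conditions: TBSOTf, TMEDA, Et2O/THF, 0 °C → rt; n-BuLi, TMEDA, −78 °C; TMSCl, −78 °C → rt; then 1 M HCl, THF, 0 °C → rt
Reagents that add atoms: chlorotrimethylsilane, C[Si](C)(C)Cl; water, O
Why: Directed ortho-metalation, in which the N-silylated carbamate is the strongest director and C5–H lies between it and the aryloxy oxygen, so lithiation at −78 °C and silyl quench should occur there; the acidic work-up then removes the N-silyl group and hydrolyses the acetal.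

Step 11
Reactants: 18 silyl carbamate aldehyde
Product: 19 2-(ArO)-4-[(isopropylcarbamoyl)oxy]-6-methyl-3-(trimethylsilyl)benzoic acid
Conditions: NaClO2, NaH2PO4, 2-methyl-2-butene, t-BuOH/THF/H2O, rt
Reagents that add atoms: sodium chlorite, [Na+].[O-]Cl=O
Why: Pinnick oxidation of the aldehyde by chlorous acid, with the alkene scavenging hypochlorous acid so that the electron-rich rings and the aryl silane are not chlorinated.

Step 12
Reactants: 19 silyl carbamate acid
Product: 20 methyl 2-(ArO)-4-[(isopropylcarbamoyl)oxy]-6-methyl-3-(trimethylsilyl)benzoate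
Conditions: TMSCHN2, toluene/MeOH, 0 °C → rt
Reagents that add atoms: (trimethylsilyl)diazomethane, C[Si](C)(C)C=[N+]=[N-]
Why: Esterification by diazomethane generated in situ is an O-alkylation of the carboxylate, insensitive to the two ortho substituents and neutral enough for the carbamate and the aryl silane.

Step 13
Reactants: 20 silyl carbamate methyl ester
Product: 22 methyl 2-(ArO)-6-methyl-4-[(trifluoromethylsulfonyl)oxy]-3-(trimethylsilyl)benzoate, via silyl phenol 21 (not isolated)
Conditions: DBU, Et2NH, MeCN, 40 °C; then PhNTf2, rt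
Reagents that add atoms: N-phenylbis(trifluoromethanesulfonimide), O=S(=O)(N(c1ccccc1)S(=O)(=O)C(F)(F)F)C(F)(F)F
Why: E1cB cleavage of the N-monoalkyl carbamate (the isocyanate is trapped by diethylamine) followed by triflation of the liberated phenoxide, the standard one-pot entry to ortho-silylaryl triflates.

Step 14
Reactants: 22 ring A silyl triflate; 23 N,N-dimethylformamide
Product: 27 methyl 2-(ArO)-3-formyl-4-hydroxy-6-methylbenzoate (tetra-O-benzyl praesorether E), via C4–C5 aryne 24 (not isolated), via benzoxete 25 (not isolated), via ortho-quinone methide 26 (not isolated)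
Conditions: CsF, DMF (dry, solvent, dilute), rt → 50 °C; then H2O
Reagents that add atoms: N,N-dimethylformamide, CN(C)C=O; water, O
Why: Desilylation at C5 by fluoride expels the C4 triflate and unveils aryne 24; the carbonyl oxygen of DMF then bonds to C4 and the C5 carbanion so created collapses onto the iminium carbon, the known insertion of an aryne into a formamide C=O bond. The four-membered benzoxete 25 is the only ring closed (stepwise, O–C4 first, then 4-exo C5–C closure) and does not persist: it opens by electrocyclic cleavage to the ortho-quinone methide 26, which water converts into the salicylaldehyde with loss of dimethylamine. No stereocentre results; the aminal carbon of 25 is transient. The step requires oxygen at C4 and carbon at C5, and the inductively withdrawing C6 aryloxy group should secure this by distorting the aryne so that nucleophiles add to the remote carbon and charge builds up next to the oxygen, as established for 3-alkoxyarynes. Chemoselectivity over the benzyl ethers, the ester and the other arene rings is expected from the large excess of DMF as solvent, the dilution and the neutral, non-reducing fluoride conditions.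

Step 15
Reactants: 27 tetra-O-benzyl praesorether E
Product: 28 praesorether E
Conditions: H2 (1 atm), Pd/C, EtOAc, rt
Reagents that add atoms: none
Why: Heterogeneous catalytic hydrogenolysis of the four aryl benzyl ethers at ambient pressure, stopped at full conversion so that the hydrogen-bonded aryl aldehyde, the ester and the diaryl ether remain.

**Compound list**

1 | 2,4-dihydroxy-6-methylbenzaldehyde (orcylaldehyde) | Cc1cc(O)cc(O)c1C=O | starting material
2 | 2,4-bis(benzyloxy)-6-methylbenzaldehyde | Cc1cc(OCc2ccccc2)cc(OCc2ccccc2)c1C=O | intermediate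
3 | 2,4-bis(benzyloxy)-6-methylphenyl formate | Cc1cc(OCc2ccccc2)cc(OCc2ccccc2)c1OC=O | intermediate
4 | 2,4-bis(benzyloxy)-6-methylphenol | Cc1cc(OCc2ccccc2)cc(OCc2ccccc2)c1O | intermediate
5 | 1,5-bis(benzyloxy)-2-(methoxymethoxy)-3-methylbenzene | COCOc1c(C)cc(OCc2ccccc2)cc1OCc1ccccc1 | intermediate
6 | [2,6-bis(benzyloxy)-3-(methoxymethoxy)-4-methylphenyl]lithium | COCOc1c(C)cc(OCc2ccccc2)c([Li])c1OCc1ccccc1 | intermediate
7 | racemic [2,4-bis(benzyloxy)-6-methylphenyl][2,6-bis(benzyloxy)-3-(methoxymethoxy)-4-methylphenyl]methanol | COCOc1c(C)cc(OCc2ccccc2)c(C(O)c2c(C)cc(OCc3ccccc3)cc2OCc2ccccc2)c1OCc1ccccc1 | intermediate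
8 | 1,3-bis(benzyloxy)-2-[2,4-bis(benzyloxy)-6-methylbenzyl]-4-(methoxymethoxy)-5-methylbenzene | COCOc1c(C)cc(OCc2ccccc2)c(Cc2c(C)cc(OCc3ccccc3)cc2OCc2ccccc2)c1OCc1ccccc1 | intermediate
9 | 2,4-bis(benzyloxy)-3-[2,4-bis(benzyloxy)-6-methylbenzyl]-6-methylphenol (ring B–C phenol, ArOH) | Oc1c(C)cc(OCc2ccccc2)c(Cc2c(C)cc(OCc3ccccc3)cc2OCc2ccccc2)c1OCc1ccccc1 | intermediate
10 | 4-bromo-2-fluoro-6-methylbenzaldehyde | Cc1cc(Br)cc(F)c1C=O | starting material
11 | 4-bromo-2-(ArO)-6-methylbenzaldehyde | O=Cc1c(C)cc(Br)cc1Oc1c(C)cc(OCc2ccccc2)c(Cc2c(C)cc(OCc3ccccc3)cc2OCc2ccccc2)c1OCc1ccccc1 | intermediate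
12 | 4-bromo-2-(ArO)-6-methylbenzaldehyde dimethyl acetal | COC(OC)c1c(C)cc(Br)cc1Oc1c(C)cc(OCc2ccccc2)c(Cc2c(C)cc(OCc3ccccc3)cc2OCc2ccccc2)c1OCc1ccccc1 | intermediate
13 | 4-(dimethoxymethyl)-3-(ArO)-5-methylphenol | COC(OC)c1c(C)cc(O)cc1Oc1c(C)cc(OCc2ccccc2)c(Cc2c(C)cc(OCc3ccccc3)cc2OCc2ccccc2)c1OCc1ccccc1 | intermediate
14 | 4-(dimethoxymethyl)-3-(ArO)-5-methylphenyl N-isopropylcarbamate | COC(OC)c1c(C)cc(OC(=O)NC(C)C)cc1Oc1c(C)cc(OCc2ccccc2)c(Cc2c(C)cc(OCc3ccccc3)cc2OCc2ccccc2)c1OCc1ccccc1 | intermediate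
15 | 4-(dimethoxymethyl)-3-(ArO)-5-methylphenyl N-(tert-butyldimethylsilyl)-N-isopropylcarbamate | COC(OC)c1c(C)cc(OC(=O)N(C(C)C)[Si](C)(C)C(C)(C)C)cc1Oc1c(C)cc(OCc2ccccc2)c(Cc2c(C)cc(OCc3ccccc3)cc2OCc2ccccc2)c1OCc1ccccc1 | intermediate
16 | C5-lithio derivative of 15 (lithium between the carbamate and aryloxy carbons) | COC(OC)c1c(C)cc(OC(=O)N(C(C)C)[Si](C)(C)C(C)(C)C)c([Li])c1Oc1c(C)cc(OCc2ccccc2)c(Cc2c(C)cc(OCc3ccccc3)cc2OCc2ccccc2)c1OCc1ccccc1 | intermediate
17 | C5-trimethylsilyl derivative of 15 | COC(OC)c1c(C)cc(OC(=O)N(C(C)C)[Si](C)(C)C(C)(C)C)c([Si](C)(C)C)c1Oc1c(C)cc(OCc2ccccc2)c(Cc2c(C)cc(OCc3ccccc3)cc2OCc2ccccc2)c1OCc1ccccc1 | intermediate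
18 | 4-formyl-3-(ArO)-5-methyl-2-(trimethylsilyl)phenyl N-isopropylcarbamate | O=Cc1c(C)cc(OC(=O)NC(C)C)c([Si](C)(C)C)c1Oc1c(C)cc(OCc2ccccc2)c(Cc2c(C)cc(OCc3ccccc3)cc2OCc2ccccc2)c1OCc1ccccc1 | intermediate
19 | 2-(ArO)-4-[(isopropylcarbamoyl)oxy]-6-methyl-3-(trimethylsilyl)benzoic acid | OC(=O)c1c(C)cc(OC(=O)NC(C)C)c([Si](C)(C)C)c1Oc1c(C)cc(OCc2ccccc2)c(Cc2c(C)cc(OCc3ccccc3)cc2OCc2ccccc2)c1OCc1ccccc1 | intermediate
20 | methyl 2-(ArO)-4-[(isopropylcarbamoyl)oxy]-6-methyl-3-(trimethylsilyl)benzoate | COC(=O)c1c(C)cc(OC(=O)NC(C)C)c([Si](C)(C)C)c1Oc1c(C)cc(OCc2ccccc2)c(Cc2c(C)cc(OCc3ccccc3)cc2OCc2ccccc2)c1OCc1ccccc1 | intermediate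
21 | methyl 2-(ArO)-4-hydroxy-6-methyl-3-(trimethylsilyl)benzoate (present as its DBU phenoxide) | COC(=O)c1c(C)cc(O)c([Si](C)(C)C)c1Oc1c(C)cc(OCc2ccccc2)c(Cc2c(C)cc(OCc3ccccc3)cc2OCc2ccccc2)c1OCc1ccccc1 | intermediate
22 | methyl 2-(ArO)-6-methyl-4-[(trifluoromethylsulfonyl)oxy]-3-(trimethylsilyl)benzoate | COC(=O)c1c(C)cc(OS(=O)(=O)C(F)(F)F)c([Si](C)(C)C)c1Oc1c(C)cc(OCc2ccccc2)c(Cc2c(C)cc(OCc3ccccc3)cc2OCc2ccccc2)c1OCc1ccccc1 | intermediate
23 | N,N-dimethylformamide | CN(C)C=O | starting material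
24 | methyl 2-(ArO)-6-methyl-3,4-didehydrobenzoate (ring A C4–C5 aryne) | COC(=O)C1=C(Oc2c(C)cc(OCc3ccccc3)c(Cc3c(C)cc(OCc4ccccc4)cc3OCc3ccccc3)c2OCc2ccccc2)C#CC=C1C | intermediate
25 | racemic ring A-fused 2-(dimethylamino)-2H-benzoxete (O on C4, aminal carbon on C5) | COC(=O)c1c(C)cc2OC(N(C)C)c2c1Oc1c(C)cc(OCc2ccccc2)c(Cc2c(C)cc(OCc3ccccc3)cc2OCc2ccccc2)c1OCc1ccccc1 | intermediate
26 | ortho-quinone methide: C4 ketone, C5 exocyclic (dimethylamino)methylene, geometry not defined | COC(=O)C1=C(Oc2c(C)cc(OCc3ccccc3)c(Cc3c(C)cc(OCc4ccccc4)cc3OCc3ccccc3)c2OCc2ccccc2)C(=CN(C)C)C(=O)C=C1C | intermediate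
27 | methyl 2-(ArO)-3-formyl-4-hydroxy-6-methylbenzoate (tetra-O-benzyl praesorether E) | COC(=O)c1c(C)cc(O)c(C=O)c1Oc1c(C)cc(OCc2ccccc2)c(Cc2c(C)cc(OCc3ccccc3)cc2OCc2ccccc2)c1OCc1ccccc1 | intermediate
28 | praesorether E | COC(=O)c1c(C)cc(O)c(C=O)c1Oc1c(C)cc(O)c(Cc2c(C)cc(O)cc2O)c1O | target

**Count and risks**

Total: 15 steps. Longest linear sequence: 15 steps from orcylaldehyde 1 (compound 2 is used twice; 10 and 23 are bought).

Step 14 (aryne insertion). What may go wrong: the aryne could be captured intramolecularly by the neighbouring electron-rich ring B or a benzyloxy oxygen, or by the product phenoxide, faster than the weakly nucleophilic DMF adds. Fallback: form the C5–carbonyl bond by carbamoyl migration instead of aryne insertion. It sets out from phenol 13 and returns at 27. Phenol 13 would be carbamoylated (ClC(O)NEt2, K2CO3, MeCN) to the N,N-diethylcarbamate acetal F1. s-BuLi/TMEDA at −78 °C would give the C5-lithio carbamate F2, which on warming should undergo the anionic ortho-Fries shift to the salicylamide acetal F3. Dilute aqueous acid would unmask the C1 aldehyde F4; Pinnick oxidation with excess 2-methyl-2-butene would give the acid F5; TMSCHN2 would give the methyl ester F6. Cp2Zr(H)Cl in THF should then reduce the tertiary amide selectively to the aldehyde, giving 27.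

Step 10 (directed silylation). What may go wrong: deprotonation between the two benzyloxy groups of ring C or at benzylic OCH2 positions (then Wittig rearrangement) could compete with lithiation at C5, or TBSOTf could open the acetal before it silylates nitrogen. Fallback: use the bromide instead of a carbamate to acidify C5–H. It sets out from bromo acetal 12 and returns at 18. LDA with TMSCl present (THF, −78 °C, in situ quench) should metalate only the C–H flanked by bromine and the aryloxy oxygen and give the bromo silane F7. Bromine–lithium exchange (n-BuLi, −78 °C) would give the aryllithium F8, B(OMe)3 the dimethyl boronate F9, and NaOH/H2O2 the silyl phenol acetal F10. i-PrNCO/Et3N would give the silyl carbamate acetal F11, whose acetal is hydrolysed with dilute acid to 18.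

Step 4 (lithiation between benzyloxy groups and addition). What may go wrong: benzylic deprotonation and [1,2]-Wittig rearrangement of the benzyl ethers could compete with ring lithiation, leaving too little aryllithium for the hindered aldehyde. Fallback: make the same aryllithium by halogen–metal exchange. It sets out from orcylaldehyde 1 and returns at aryllithium 6. Orcylaldehyde 1 would be iodinated between its two hydroxyls (ICl, AcOH; the other free position is flanked by the methyl group) to 2,4-dihydroxy-3-iodo-6-methylbenzaldehyde F12. Dibenzylation as in step 1 would give F13; mCPBA would give the aryl formate F14, and methanolysis the iodophenol F15; NaH/MOMCl would give the MOM ether F16. Iodine–lithium exchange (n-BuLi, THF, −78 °C) would then deliver aryllithium 6 without any deprotonation, and addition to 2 continues as in step 4.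

**Further compounds**

F1 | step 14 | 4-(dimethoxymethyl)-3-(ArO)-5-methylphenyl N,N-diethylcarbamate | COC(OC)c1c(C)cc(OC(=O)N(CC)CC)cc1Oc1c(C)cc(OCc2ccccc2)c(Cc2c(C)cc(OCc3ccccc3)cc2OCc2ccccc2)c1OCc1ccccc1
F2 | step 14 | C5-lithio derivative of F1 | COC(OC)c1c(C)cc(OC(=O)N(CC)CC)c([Li])c1Oc1c(C)cc(OCc2ccccc2)c(Cc2c(C)cc(OCc3ccccc3)cc2OCc2ccccc2)c1OCc1ccccc1
F3 | step 14 | 3-(dimethoxymethyl)-2-(ArO)-N,N-diethyl-6-hydroxy-4-methylbenzamide | COC(OC)c1c(C)cc(O)c(C(=O)N(CC)CC)c1Oc1c(C)cc(OCc2ccccc2)c(Cc2c(C)cc(OCc3ccccc3)cc2OCc2ccccc2)c1OCc1ccccc1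
F4 | step 14 | 2-(ArO)-N,N-diethyl-3-formyl-6-hydroxy-4-methylbenzamide | O=Cc1c(C)cc(O)c(C(=O)N(CC)CC)c1Oc1c(C)cc(OCc2ccccc2)c(Cc2c(C)cc(OCc3ccccc3)cc2OCc2ccccc2)c1OCc1ccccc1
F5 | step 14 | 2-(ArO)-3-(diethylcarbamoyl)-4-hydroxy-6-methylbenzoic acid | OC(=O)c1c(C)cc(O)c(C(=O)N(CC)CC)c1Oc1c(C)cc(OCc2ccccc2)c(Cc2c(C)cc(OCc3ccccc3)cc2OCc2ccccc2)c1OCc1ccccc1
F6 | step 14 | methyl 2-(ArO)-3-(diethylcarbamoyl)-4-hydroxy-6-methylbenzoate | COC(=O)c1c(C)cc(O)c(C(=O)N(CC)CC)c1Oc1c(C)cc(OCc2ccccc2)c(Cc2c(C)cc(OCc3ccccc3)cc2OCc2ccccc2)c1OCc1ccccc1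
F7 | step 10 | 4-bromo-2-(ArO)-6-methyl-3-(trimethylsilyl)benzaldehyde dimethyl acetal | COC(OC)c1c(C)cc(Br)c([Si](C)(C)C)c1Oc1c(C)cc(OCc2ccccc2)c(Cc2c(C)cc(OCc3ccccc3)cc2OCc2ccccc2)c1OCc1ccccc1
F8 | step 10 | C4-lithio analogue of F7 (lithium in place of bromine) | COC(OC)c1c(C)cc([Li])c([Si](C)(C)C)c1Oc1c(C)cc(OCc2ccccc2)c(Cc2c(C)cc(OCc3ccccc3)cc2OCc2ccccc2)c1OCc1ccccc1
F9 | step 10 | dimethyl [4-(dimethoxymethyl)-3-(ArO)-5-methyl-2-(trimethylsilyl)phenyl]boronate | COC(OC)c1c(C)cc(B(OC)OC)c([Si](C)(C)C)c1Oc1c(C)cc(OCc2ccccc2)c(Cc2c(C)cc(OCc3ccccc3)cc2OCc2ccccc2)c1OCc1ccccc1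
F10 | step 10 | 4-(dimethoxymethyl)-3-(ArO)-5-methyl-2-(trimethylsilyl)phenol | COC(OC)c1c(C)cc(O)c([Si](C)(C)C)c1Oc1c(C)cc(OCc2ccccc2)c(Cc2c(C)cc(OCc3ccccc3)cc2OCc2ccccc2)c1OCc1ccccc1
F11 | step 10 | 4-(dimethoxymethyl)-3-(ArO)-5-methyl-2-(trimethylsilyl)phenyl N-isopropylcarbamate | COC(OC)c1c(C)cc(OC(=O)NC(C)C)c([Si](C)(C)C)c1Oc1c(C)cc(OCc2ccccc2)c(Cc2c(C)cc(OCc3ccccc3)cc2OCc2ccccc2)c1OCc1ccccc1
F12 | step 4 | 2,4-dihydroxy-3-iodo-6-methylbenzaldehyde | Cc1cc(O)c(I)c(O)c1C=O
F13 | step 4 | 2,4-bis(benzyloxy)-3-iodo-6-methylbenzaldehyde | Cc1cc(OCc2ccccc2)c(I)c(OCc2ccccc2)c1C=O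
F14 | step 4 | 2,4-bis(benzyloxy)-3-iodo-6-methylphenyl formate | Cc1cc(OCc2ccccc2)c(I)c(OCc2ccccc2)c1OC=O
F15 | step 4 | 2,4-bis(benzyloxy)-3-iodo-6-methylphenol | Cc1cc(OCc2ccccc2)c(I)c(OCc2ccccc2)c1O
F16 | step 4 | 1,3-bis(benzyloxy)-2-iodo-4-(methoxymethoxy)-5-methylbenzene | COCOc1c(C)cc(OCc2ccccc2)c(I)c1OCc1ccccc1
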